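## Retrosynthetic overview

1. Target ⇐ C11 acetylation and desilylation ⇐ α-methylenation (Mannich–decarboxylation) of an α-carboxy ε-lactone ⇐ opening of an (11S,12S)-epoxide at C12 by a malonic acid (inversion).
2. THF ring (C4–O–C7, C8–OH) ⇐ osmium-catalysed oxidative cyclisation of a (3R,4R)-3,4-diol onto the (E)-C7=C8 alkene.
3. Key disconnection C3–C4: the 14-membered carbocycle and the 3,4-diol come from a keto-aldehyde by ketyl (umpoled carbonyl carbon) pinacol macrocyclisation.
4. Keto-aldehyde ⇐ organocatalytic malonate Michael addition (sets C1) ⇐ cross-metathesis of (5E,9E)-farnesylacetone with crotonaldehyde.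
5. Ring order: 14-membered carbocycle → THF → ε-lactone; the α-methylene group is installed last.

Assumption: commercial farnesylacetone is used as the pure (5E,9E) isomer, and cembrane numbering is used in all names (C1 bears the acrylate unit, C16 is the lactone carbonyl, C17 the exocyclic methylene).

## Route

Step 1
Reactants: 1 (5E,9E)-farnesylacetone; 2 (E)-crotonaldehyde
Product: 3 (2E,6E,10E)-6,10-dimethyl-14-oxopentadeca-2,6,10-trienal
Conditions: 2 (5 equiv), second-generation Hoveyda–Grubbs catalyst RuCl2(H2IMes)(=CH-C6H4-2-OiPr) (5 mol %), CH2Cl2, 40 °C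
Reagents that add atoms: none
Why: Olefin cross-metathesis in which the terminal isopropylidene is the only accessible alkene (the two internal trisubstituted alkenes and the ketone are spectators), giving the (E)-enal with loss of volatile 2-methylbut-2-ene; no stereocentre is formed.

Step 2
Reactants: 3 (2E,6E,10E)-6,10-dimethyl-14-oxopentadeca-2,6,10-trienal; 4 dibenzyl malonate
Product: 5 dibenzyl 2-[(3R,6E,10E)-6,10-dimethyl-1,14-dioxopentadeca-6,10-dien-3-yl]malonate
Conditions: (S)-2-{bis[3,5-bis(trifluoromethyl)phenyl](trimethylsilyloxy)methyl}pyrrolidine (10 mol %), EtOH, 0 °C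
Reagents that add atoms: none
Why: Iminium-catalysed (Jørgensen–Hayashi) Michael addition in which the (S)-diarylprolinol silyl ether shields one face of the E-iminium ion, so the malonate adds to the open face and sets C1 as (R); the methyl ketone does not condense with the hindered amine.

Step 3
Reactants: 5 dibenzyl 2-[(3R,6E,10E)-6,10-dimethyl-1,14-dioxopentadeca-6,10-dien-3-yl]malonate
Product: 6 dibenzyl 2-[(1R,3R,4R,7E,11E)-3,4-dihydroxy-4,8,12-trimethylcyclotetradeca-7,11-dien-1-yl]malonate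
Conditions: TiCl3(DME)1.5, Zn–Cu couple, DME, 25 °C, syringe-pump addition of 5 over 30 h (final 2 mM); aq. K2CO3
Reagents that add atoms: none
Why: McMurry-type titanium pinacol macrocyclisation (a known way to close 14-membered cembranoid 3,4-diols) in which the titanium ketyl of the aldehyde, an acyl-anion-type umpoled carbon, attacks the ketone carbon C4 so that two electrophilic carbonyl carbons are joined; the large ring favours the trans (threo) diol and the peripheral C1 malonate is expected to bias it towards (3R,4R), the minor diastereomers being removed by chromatography.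

Step 4
Reactants: 6 dibenzyl 2-[(1R,3R,4R,7E,11E)-3,4-dihydroxy-4,8,12-trimethylcyclotetradeca-7,11-dien-1-yl]malonate
Product: 7 dibenzyl 2-[(1R,3R,4R,7S,8S,11E)-4,7-epoxy-3,8-dihydroxy-4,8,12-trimethylcyclotetradec-11-en-1-yl]malonate
Conditions: K2OsO2(OH)4 (5 mol %), pyridine N-oxide, citric acid, Cu(OTf)2 (cat.), MeCN/aq. pH 6.5 buffer, 50 °C
Reagents that add atoms: pyridine N-oxide, [O-][n+]1ccccc1
Why: Donohoe osmium-catalysed oxidative cyclisation in which the osmium glycolate of the 3,4-diol delivers the C4 oxygen and an oxo ligand syn across the (E)-C7=C8 alkene through a compact transition state that can only give the cis-2,5-THF, so C7 (S) and C8 (S) follow from C4; the C11=C12 alkene is out of reach.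

Step 5
Reactants: 7 dibenzyl 2-[(1R,3R,4R,7S,8S,11E)-4,7-epoxy-3,8-dihydroxy-4,8,12-trimethylcyclotetradec-11-en-1-yl]malonate
Product: 9 dibenzyl 2-[(1R,3R,4R,7S,8S,11E)-3-acetoxy-4,7-epoxy-4,8,12-trimethyl-8-(triethylsilyloxy)cyclotetradec-11-en-1-yl]malonate, via C3 monoacetate 8 (not isolated)
Conditions: Ac2O, pyridine, DMAP (cat.), CH2Cl2, 0 °C; MeOH quench, evaporate; TESOTf, 2,6-lutidine, CH2Cl2, −40 to 0 °C
Reagents that add atoms: acetic anhydride, CC(=O)OC(C)=O; triethylsilyl trifluoromethanesulfonate, CC[Si](CC)(CC)OS(=O)(=O)C(F)(F)F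
Why: Acylation then silylation, in which DMAP-catalysed acetylation is selective for the secondary C3 hydroxyl and the silyl triflate then caps the tertiary C8 hydroxyl so that it cannot open the later epoxide (and the C3 hydroxyl can no longer lactonise onto the malonate).

Step 6
Reactants: 9 dibenzyl 2-[(1R,3R,4R,7S,8S,11E)-3-acetoxy-4,7-epoxy-4,8,12-trimethyl-8-(triethylsilyloxy)cyclotetradec-11-en-1-yl]malonate
Product: 10 dibenzyl 2-[(1R,3R,4R,7S,8S,11S,12S)-3-acetoxy-4,7:11,12-diepoxy-4,8,12-trimethyl-8-(triethylsilyloxy)cyclotetradecan-1-yl]malonate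
Conditions: ent-Shi ketone (from L-fructose, 30 mol %), KHSO5 (as Oxone), K2CO3, Bu4NHSO4, MeCN/CH2(OMe)2/aq. Na2B4O7, 0 °C
Reagents that add atoms: potassium peroxymonosulfate, [K+].[O-]S(=O)(=O)OO
Why: Shi asymmetric epoxidation in which the chiral dioxirane attacks the only remaining alkene, a trisubstituted (E)-olefin, through the spiro transition state to give the (11S,12S)-epoxide under reagent control.

Step 7
Reactants: 10 dibenzyl 2-[(1R,3R,4R,7S,8S,11S,12S)-3-acetoxy-4,7:11,12-diepoxy-4,8,12-trimethyl-8-(triethylsilyloxy)cyclotetradecan-1-yl]malonate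
Product: 12 (1R,3R,4R,7S,8S,11S,12R)-3-acetoxy-4,7-epoxy-11-hydroxy-8-(triethylsilyloxy)cembran-16,12-olide-15-carboxylic acid (C15 epimers), via malonic diacid 11 (not isolated)
Conditions: H2 (1 atm), Pd/C, EtOAc, 23 °C; filter; CH2Cl2, PPTS (cat.), 23 °C
Reagents that add atoms: none
Why: Hydrogenolysis of both benzyl esters (no alkene is left to reduce) frees the malonic acid, which then opens the protonated epoxide in an acid-catalysed 7-exo lactonisation at the tertiary carbon C12 with inversion (12S to 12R) while C11 keeps its oxygen as (S).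

Step 8
Reactants: 12 (1R,3R,4R,7S,8S,11S,12R)-3-acetoxy-4,7-epoxy-11-hydroxy-8-(triethylsilyloxy)cembran-16,12-olide-15-carboxylic acid
Product: 13 11-O-desacetyl-8-O-triethylsilyl derivative of the target
Conditions: (CH2O)n, Et2NH, THF, 23 to 60 °C
Reagents that add atoms: formaldehyde (from paraformaldehyde), C=O
Why: Mannich reaction with decarboxylative elimination (the classic α-methylenation of α-carboxy lactones), in which the iminium ion is attacked at C15 and loss of CO2 and Et2NH leaves the exocyclic methylene; no stereocentre is touched.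

Step 9
Reactants: 13 11-O-desacetyl-8-O-triethylsilyl derivative of the target
Product: 15 target, via C8 silyl ether 14 (not isolated)
Conditions: Ac2O, pyridine, DMAP, CH2Cl2, 23 °C; then HF·pyridine, THF, 0 to 23 °C
Reagents that add atoms: acetic anhydride, CC(=O)OC(C)=O
Why: DMAP-catalysed acetylation of the secondary C11 hydroxyl followed by fluoride cleavage of the tertiary silyl ether, so that the tertiary C8 hydroxyl is never exposed to the acylating agent and the α-methylene lactone sees only buffered HF.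

Stereocentres: C1 in step 2; C3 and C4 in step 3; C7 and C8 in step 4; C11 and C12 in step 6, with C12 inverted in step 7.

## Compound list

1 | (5E,9E)-farnesylacetone, (5E,9E)-6,10,14-trimethylpentadeca-5,9,13-trien-2-one | CC(=O)CC/C=C(\C)CC/C=C(\C)CCC=C(C)C | starting material
2 | (E)-crotonaldehyde, (E)-but-2-enal | C/C=C/C=O | starting material
3 | (2E,6E,10E)-6,10-dimethyl-14-oxopentadeca-2,6,10-trienal | CC(=O)CC/C=C(\C)CC/C=C(\C)CC/C=C/C=O | intermediate
4 | dibenzyl malonate | O=C(CC(=O)OCc1ccccc1)OCc1ccccc1 | starting material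
5 | dibenzyl 2-[(3R,6E,10E)-6,10-dimethyl-1,14-dioxopentadeca-6,10-dien-3-yl]malonate | O=CC[C@@H](CC/C(C)=C/CC/C(C)=C/CCC(C)=O)C(C(=O)OCc1ccccc1)C(=O)OCc1ccccc1 | intermediate
6 | dibenzyl 2-[(1R,3R,4R,7E,11E)-3,4-dihydroxy-4,8,12-trimethylcyclotetradeca-7,11-dien-1-yl]malonate (macrocyclic diol) | [C@H]1(C(C(=O)OCc2ccccc2)C(=O)OCc2ccccc2)C[C@@H](O)[C@](C)(O)CC/C=C(\C)CC/C=C(\C)CC1 | intermediate
7 | dibenzyl 2-[(1R,3R,4R,7S,8S,11E)-4,7-epoxy-3,8-dihydroxy-4,8,12-trimethylcyclotetradec-11-en-1-yl]malonate (THF diol) | [C@H]1(C(C(=O)OCc2ccccc2)C(=O)OCc2ccccc2)C[C@@H](O)[C@@]3(C)CC[C@H](O3)[C@@](C)(O)CC/C=C(\C)CC1 | intermediate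
8 | 3-O-acetate of 7 (C8 hydroxyl free) | [C@H]1(C(C(=O)OCc2ccccc2)C(=O)OCc2ccccc2)C[C@@H](OC(C)=O)[C@@]3(C)CC[C@H](O3)[C@@](C)(O)CC/C=C(\C)CC1 | intermediate
9 | dibenzyl 2-[(1R,3R,4R,7S,8S,11E)-3-acetoxy-4,7-epoxy-4,8,12-trimethyl-8-(triethylsilyloxy)cyclotetradec-11-en-1-yl]malonate | [C@H]1(C(C(=O)OCc2ccccc2)C(=O)OCc2ccccc2)C[C@@H](OC(C)=O)[C@@]3(C)CC[C@H](O3)[C@@](C)(O[Si](CC)(CC)CC)CC/C=C(\C)CC1 | intermediate
10 | (11S,12S)-11,12-epoxide of 9 | [C@H]1(C(C(=O)OCc2ccccc2)C(=O)OCc2ccccc2)C[C@@H](OC(C)=O)[C@@]3(C)CC[C@H](O3)[C@@](C)(O[Si](CC)(CC)CC)CC[C@@H]4O[C@@]4(C)CC1 | intermediate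
11 | malonic diacid corresponding to 10 | [C@H]1(C(C(=O)O)C(=O)O)C[C@@H](OC(C)=O)[C@@]3(C)CC[C@H](O3)[C@@](C)(O[Si](CC)(CC)CC)CC[C@@H]4O[C@@]4(C)CC1 | intermediate
12 | (1R,3R,4R,7S,8S,11S,12R)-3-acetoxy-4,7-epoxy-11-hydroxy-8-(triethylsilyloxy)cembran-16,12-olide-15-carboxylic acid (C15 epimers) | OC(=O)C1C(=O)O[C@]2(C)CC[C@@H]1C[C@@H](OC(C)=O)[C@@]1(C)CC[C@H](O1)[C@@](C)(O[Si](CC)(CC)CC)CC[C@@H]2O | intermediate
13 | 11-O-desacetyl-8-O-triethylsilyl derivative of the target | C=C1C(=O)O[C@]2(C)CC[C@@H]1C[C@@H](OC(C)=O)[C@@]1(C)CC[C@H](O1)[C@@](C)(O[Si](CC)(CC)CC)CC[C@@H]2O | intermediate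
14 | 8-O-triethylsilyl derivative of the target | C=C1C(=O)O[C@]2(C)CC[C@@H]1C[C@@H](OC(C)=O)[C@@]1(C)CC[C@H](O1)[C@@](C)(O[Si](CC)(CC)CC)CC[C@@H]2OC(C)=O | intermediate
15 | target | C=C1C(=O)O[C@]2(C)CC[C@@H]1C[C@@H](OC(C)=O)[C@@]1(C)CC[C@H](O1)[C@@](C)(O)CC[C@@H]2OC(C)=O | target

## Step count and risks

Total step count: 9. Longest linear sequence: 9 (fully linear from 1).

**Step 3 (pinacol macrocyclisation).** The threo preference rests on the general trend for large-ring titanium pinacols, and the facial sense relative to the remote C1 centre is not secured, so a mixture of diols is possible. Simple reduction of the aldehyde is a further side reaction.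

The fallback separates ring closure from stereocontrol; it sets out from 1 and comes back at 6. Treat 1 with KN(SiMe3)2 and PhNTf2 at −78 °C to give the kinetic enol triflate F1. Carry this through the same cross-metathesis with 2 to the enal triflate F2, and through the same organocatalytic Michael addition of 4 to the aldehyde triflate F3. Close the ring by a catalytic asymmetric Nozaki–Hiyama–Kishi reaction (CrCl2 with a chiral sulfonamide ligand, NiCl2, Mn, Cp2ZrCl2, MeCN) to give the exo-methylene allylic alcohol F4, in which C3 is set by the ligand. Epoxidise with VO(acac)2 and t-BuOOH to the spiro-epoxide F5; hydroxyl direction and allylic 1,2-strain give the erythro isomer, which corresponds to the (4R) carbinol. Finally deprotonate the malonate with NaH and open the epoxide at its methylene carbon with LiEt3BH to give 6.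

**Step 4 (oxidative cyclisation).** The transannular cyclisation may be slow, and in the warm, weakly acidic medium the free C3 hydroxyl of 6 can lactonise onto a benzyl ester, which removes the diol that the osmium needs.

**Step 1 (cross-metathesis).** The catalyst may also attack the internal trisubstituted alkenes or stall at low conversion.

The fallback sets out from 1 and comes back at 3. Treat 1 with NBS in aqueous THF and then K2CO3 in MeOH to give the terminal epoxide F6. Cleave it with HIO4·2H2O to the keto-aldehyde F7. An aldehyde-selective Wittig reaction with Ph3P=CHCHO then gives 3.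

## Further compounds

F1 | step 3 | (5E,9E)-6,10,14-trimethylpentadeca-1,5,9,13-tetraen-2-yl trifluoromethanesulfonate | C=C(OS(=O)(=O)C(F)(F)F)CC/C=C(\C)CC/C=C(\C)CCC=C(C)C
F2 | step 3 | (5E,9E,13E)-6,10-dimethyl-15-oxopentadeca-1,5,9,13-tetraen-2-yl trifluoromethanesulfonate | C=C(OS(=O)(=O)C(F)(F)F)CC/C=C(\C)CC/C=C(\C)CC/C=C/C=O
F3 | step 3 | dibenzyl 2-[(3R,6E,10E)-6,10-dimethyl-1-oxo-14-(trifluoromethylsulfonyloxy)pentadeca-6,10,14-trien-3-yl]malonate | O=CC[C@@H](CC/C(C)=C/CC/C(C)=C/CCC(=C)OS(=O)(=O)C(F)(F)F)C(C(=O)OCc1ccccc1)C(=O)OCc1ccccc1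
F4 | step 3 | dibenzyl 2-[(1R,3R,7E,11E)-3-hydroxy-8,12-dimethyl-4-methylidenecyclotetradeca-7,11-dien-1-yl]malonate | [C@H]1(C(C(=O)OCc2ccccc2)C(=O)OCc2ccccc2)C[C@@H](O)C(=C)CC/C=C(\C)CC/C=C(\C)CC1
F5 | step 3 | dibenzyl 2-[(1R,3R,4S,7E,11E)-4,18-epoxy-3-hydroxy-4,8,12-trimethylcyclotetradeca-7,11-dien-1-yl]malonate (spiro-epoxide on C4) | [C@H]1(C(C(=O)OCc2ccccc2)C(=O)OCc2ccccc2)C[C@@H](O)[C@@]4(CO4)CC/C=C(\C)CC/C=C(\C)CC1
F6 | step 1 | (5E,9E)-13,14-epoxy-6,10,14-trimethylpentadeca-5,9-dien-2-one | CC(=O)CC/C=C(\C)CC/C=C(\C)CCC1OC1(C)C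
F7 | step 1 | (4E,8E)-4,8-dimethyl-12-oxotrideca-4,8-dienal | CC(=O)CC/C=C(\C)CC/C=C(\C)CCC=O
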